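**Stall half-life.** The ratio 3.16 opens the reckoning: in the summer run the gain of target per minute fell by that factor from the interval 0.333 min to 1.00 min to the interval 1.50 min to 2.50 min, whose middles lie 1.33 min apart. Yet 54.5 % of the starting material still stood at 5.00 min, so we read the fall as catalyst deactivation, taken as first order. That gives the stall half-life, the time in which the rate of making target halves once a run is under way, here a reading from the summer run: 0.804 min.

| flask | starting material | reagent | capture agent | free catalyst | remark |
|---|---|---|---|---|---|
| dusk | 0.44 M | 0.60 equiv | 0.044 M | 0.3 mol% | run made earlier |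
| summer | 0.44 M | 1.4 equiv | 0.044 M | 0.3 mol% | run made earlier |
| spring | 0.44 M | 0.90 equiv | 0.044 M | 0.45 mol% | run made earlier |
| flask | 0.44 M | 0.900 equiv | 0.0440 M | 0.3 mol% |  |

| run | time / min | target / % | starting material / % |
|---|---|---|---|
| dusk | 0.417 | 1.7 | 76.9 |
| dusk | 0.667 | 2.8 | 72.2 |
| dusk | 1.00 | 4.0 | 68.0 |
| dusk | 2.00 | 7.5 | 62.1 |
| dusk | 3.00 | 8.0 | 60.0 |
| dusk | 5.00 | 10.1 | 58.5 |
| summer | 0.333 | 2.9 | 79.4 |
| summer | 1.00 | 8.8 | 66.1 |
| summer | 1.50 | 12.9 | 61.6 |
| summer | 2.50 | 15.7 | 56.3 |
| summer | 4.00 | 18.7 | 54.3 |
| summer | 5.00 | 18.9 | 54.5 |
| spring | 0.417 | 4.7 | 72.4 |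
| spring | 0.667 | 7.3 | 66.1 |
| spring | 1.33 | 13.2 | 58.4 |
| spring | 2.50 | 17.2 | 53.6 |
| spring | 5.00 | 19.9 | 50.7 |

(standard deviation of a reading: 0.3 percentage points)

1. apparent order in reagent when 20 % of the starting material are converted (percent change of the rate of making target for one percent more reagent charged)
2. factor on the rate of making target when 20 % of the starting material are converted if free catalyst is charged twice over

- the numbers in the tables scatter by 0.3 percentage points (one standard deviation)

**Reagent.** Dusk and summer carry the same catalyst loading, so we take the fading as equal at equal time, and the half-life drops out. At 1.00 min they read 4.0 % and 8.8 % target, which for 0.60 equiv against 1.4 equiv gives an order of 0.931.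

**Catalyst.** Summer reads 79.4 % starting material at 0.333 min, so we put the 20 % mark for the flask there. By hand, we take doubled catalyst to reach the mark in 0.167 min, which saves 0.207 half-lives of fading. The factor is then two times 1.15, or 2.31.

**The forecast.** It gives order 0.9 and factor 2.7, and adds: “The estimate rests on one comparison, so the range is wide.” Our order is 0.931 against its 0.9, and our factor of 2.31 is lower than its 2.7.

**The flask.** It gives order 0.92 and factor 2.40.

    open intermediate + capture agent → trapped intermediate (k = 0.290 /M/s)
    free catalyst → spent catalyst (k = 0.0120 /s)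
    starting material + free catalyst ⇌ free catalyst + open intermediate (K = 0.430, k = 13.0 /M/s)
    reagent + free catalyst + open intermediate → free catalyst + target (k = 20.0 /M²/s)

At 0.400 min the flask holds 75.0 % of its catalyst free and 25.0 % spent. Counted in stall half-lives, 2.00 min is 2.49 of them and leaves 17.8 %, while the flask holds 23.7 % free. In the spring run the same count gives a factor of 0.205 on the gain per minute between its last two intervals, and its readings give 0.316.

(The runs come from a simulation on assumed constants; scatter was added.)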